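Pdt is the one thing you read, so every judgement about this flask has to come from how fast Pdt appears when a setting is turned. Here is what is charged, what was read and what is asked.

the same everywhere: Ctl 0.00200 M

| run | Sbt | Pdt | time |
|---|---|---|---|
| oak | 0.400 M |  |  |
| cedar | 0.240 M |  |  |
| alder | 0.400 M | 0.200 M |  |
| elm | 2.00 M |  | 13 min |

| run | time / min | [Pdt] / M |
|---|---|---|
| oak run | 0.52 | 0.018 |
| oak run | 0.89 | 0.029 |
| oak run | 1.5 | 0.041 |
| oak run | 2.6 | 0.063 |
| oak run | 4.4 | 0.103 |
| oak run | 7.6 | 0.134 |
| oak run | 13 | 0.150 |
| cedar run | 0.52 | 0.019 |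
| cedar run | 0.89 | 0.026 |
| cedar run | 1.5 | 0.046 |
| cedar run | 2.6 | 0.074 |
| cedar run | 4.4 | 0.092 |
| cedar run | 7.6 | 0.106 |
| cedar run | 13 | 0.102 |
| alder run | 0.52 | 0.204 |
| alder run | 0.89 | 0.202 |
| alder run | 1.5 | 0.204 |
| alder run | 2.6 | 0.205 |
| alder run | 4.4 | 0.212 |
| alder run | 7.6 | 0.218 |
| alder run | 13 | 0.215 |

(scatter of a reading: 0.003 M)

- the exponent of [Sbt] in the starting rate at the charge of the oak run (at the point where two percent of the Sbt have become Pdt) (one fixed amount of Pdt, the same in the runs compared)
- Pdt in the elm run at 13 min, as a share of the Sbt charged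

- Overall: Sbt -> Pdt, with Ctl as catalyst.
- Constant volume, constant temperature.
- The analysis sees a species whether free or bound.
- An order is taken over about fifteen percent of the charge, up and down.

Turn the Sbt charge first. By hand, a pace that followed the charge would put cedar at 0.0378 M at 2.6 min, from oak's 0.063 M. Cedar reads 0.074 M, more than oak, with less Sbt charged. Divide cedar's mean pace over the first 2.6 min by oak's over the same span and the span cancels, which leaves an apparent order in Sbt for that span, my working exponent linking a change of charge to a change of pace:

order = ln(cedar Pdt / oak Pdt) / ln(cedar charge / oak charge) = −0.315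

It is a reading for that span, with the scatter of two readings in it. Over the first 13 min the same division gives 0.755, so the figure belongs to the span it was read over.

Now turn the Pdt charge. By hand, a bystander Pdt would leave alder making what oak made by 7.6 min, which is 0.134 M. Alder has made 0.0180 M, less than oak. Added Pdt slows this flask.

Last, the elm charge. I carry oak's mean pace over the first 2.6 min, 0.0242 M min⁻¹, up to elm's charge:

Pdt in elm = pace × (elm charge / oak charge)^order × time = 0.190 M, or 9.49% of the Sbt charged

That amount is close to alder's Pdt charge, so I hold my figure as a high one.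

The forecast differs from me. Noting that the runs “start at almost the same rate”, it gives an order of 0.1 (−0.2 to 0.4) and 17% for elm (11% to 23%).

The elm flask gives 7.26% of its Sbt charge as Pdt, and the order at oak's charge is −0.51. These are the steps behind the readings:

    Ctl + Sbt ⇌ Ctl.Sbt, settled at all times (26.50 M⁻¹)
    Ctl.Sbt ⇌ Pdt + Ctl (87.60 min⁻¹, 2106 M⁻¹ min⁻¹)
    2 Sbt ⇌ Sbt2, settled at all times (2.190 M⁻¹)
    Ctl.Sbt + Sbt ⇌ Ctl.Sbt2, settled at all times (22.70 M⁻¹)

The association of Ctl.Sbt with a second Sbt to Ctl.Sbt2, known as substrate inhibition, moves the readings by 13 in root mean square, in units of the scatter. Now put the order to work on the rates where two percent of oak's Sbt have turned. Oak's 0.029 M min⁻¹, multiplied by the charge ratio raised to the order, gives 0.0340 M min⁻¹ for cedar, and cedar's rate at that point is 0.037 M min⁻¹.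

All runs were computed for substances that don't exist, and the scatter is random.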